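Set the constant of the uncatalysed step against that of the step that needs by-product: this ratio tells when the flask changes its law.

    partner + protic impurity → quenched reagent (k1 = 0.794 L mol⁻¹ h⁻¹, Ea1 = 69.0 kJ mol⁻¹)
    substrate + partner + by-product → target + 2 by-product (k2 = 1.11 L² mol⁻² h⁻¹, Ea2 = 55.0 kJ mol⁻¹)
    substrate + partner → target + by-product (k3 = 0.00215 L mol⁻¹ h⁻¹, Ea3 = 85.0 kJ mol⁻¹)
    (constants at 100 °C)

the same everywhere: substrate 0.35 M; partner 1.05 M; protic impurity 0.0700 M; time 30 h
- Sunday's: at 100 °C until 20 h, from then on at 80 °C
- Saturday's: temperature 100 °C
- Wednesday's: temperature 80 °C

* the flask that comes out highest in amount of target, in percent of the substrate charged, or "all alike" when all lie within 1.5 percentage points (Sunday's / Saturday's / Wednesday's / all alike)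
* target at the end, in percent of the substrate charged, Sunday's
* target at the end, in percent of the substrate charged, Saturday's
* target at the end, in percent of the substrate charged, Wednesday's

- all constants are for 100 °C and move with temperature by the activation energies

Start with the bench rule. Partner stands at 3.00 equivalents, so treat it as constant and the substrate as pseudo-first-order. Call the uncatalysed constant ks, 0.00215 L mol⁻¹ h⁻¹. The rule then promises a substrate lifetime of 443 h, longer than the 30 h run, so 6.55% target at the end.

Now find where the rule stops. Call the by-product constant ka, 1.11 L² mol⁻² h⁻¹, and the by-product concentration W. The two steps run in the ratio ka·W/ks, so they match at W* = ks/ka = 0.00194 M. That is 0.553% of the substrate charge, so the rule stops once that share has turned over.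

Solve both ends instead. Let the quench take its 0.0700 M of partner, and hold partner at B = 0.980 M. Early on, with substrate charge A, W grows exponentially at λ = ka·B·A = 0.381 h⁻¹. Late on, substrate decays at that same λ. Join the ends: converted over unconverted substrate grows roughly as exp(λ(t − τ)), with τ = ln(A/W*)/λ = 13.6 h. Call this the take-off time τ, the hour when converted and unconverted substrate are equal.

For Saturday's, τ falls inside the run, and the curve gives 99.8%. For Wednesday's, divide ka by 2.7 and ks by 4.7. Then λ is 0.140 h⁻¹ and τ is 41.2 h, beyond the end of the run. The curve gives 17.3%. Sunday's matches Saturday's until 20 h, which is later than τ, so expect it between the two.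

The forecast names Saturday's, with 93.3% for Sunday's, 98.5% for Saturday's and 17% for Wednesday's. Its grounds for the cold flask: “the flask is still in its induction phase at 30 h”.

The simulation gives Saturday's, with 93.3%, 98.5% and 17.0% in the same order, so the forecast holds.

Read Wednesday's as late, not poor: by 300 h it also reaches 100%. In τ, ka stands in λ, while ks stands inside a logarithm. The gap between Saturday's and Wednesday's is 82 percentage points; with the temperature dependence of the by-product step taken away, it is 28 points. With the temperature dependence of the uncatalysed step taken away instead, it is 79 points.

Now take Saturday's with 0.14 M of substrate. λ falls to 0.152 h⁻¹, τ moves to 28.1 h, and the curve gives 57.2%. The simulation gives 55.6% at 30.0 h.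

The constants used here belong to no real substance.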